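Readings and results are simulated for an exercise, noise included.

One thing held still in the three earlier runs while D, E and G fell: the ratio of G to E. I called it ρ, the summed G over the summed E of all readings, 0.394.

| flask | D | L | X | remark | time |
|---|---|---|---|---|---|
| birch | 26 mM | 130 mM | 1.7 mM | run made earlier |  |
| ash | 26 mM | 130 mM | 3.9 mM | run made earlier |  |
| elm | 13 mM | 130 mM | 2.6 mM | run made earlier |  |
| flask | 26 mM | 130 mM | 2.6 mM |  | 20 min |

| run | time / min | G / % | E / % | D / % |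
|---|---|---|---|---|
| birch | 1.33 | 18.1 | 47.3 | 9.2 |
| birch | 4.00 | 14.2 | 37.5 | 6.9 |
| birch | 6.00 | 12.7 | 30.1 | 6.3 |
| birch | 10.0 | 8.7 | 20.8 | 4.1 |
| birch | 15.0 | 5.5 | 12.6 | 2.6 |
| birch | 20.0 | 2.5 | 8.2 | 1.4 |
| birch | 25.0 | 2.0 | 5.6 | 0.6 |
| ash | 3.00 | 16.4 | 40.8 | 7.9 |
| ash | 6.00 | 12.2 | 30.3 | 5.2 |
| ash | 10.0 | 8.3 | 20.2 | 4.1 |
| ash | 15.0 | 5.3 | 11.9 | 3.2 |
| ash | 20.0 | 3.8 | 7.7 | 1.3 |
| ash | 25.0 | 2.4 | 5.6 | 1.3 |
| elm | 2.00 | 17.3 | 45.4 | 7.8 |
| elm | 4.00 | 14.5 | 36.5 | 6.7 |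
| elm | 6.00 | 11.6 | 30.4 | 5.8 |
| elm | 12.0 | 5.8 | 17.8 | 3.1 |
| elm | 25.0 | 1.9 | 5.6 | 0.4 |

(standard deviation of a reading: 0.5 percentage points)

- the analysis behind the earlier runs scatters by 0.5 percentage points, standard deviation

- ratio of G to E at 0.15 s
- ratio of G to E at 20 min

I went down the time scales from the fastest. At 0.15 s no run has a reading, and the earliest, 1.33 min in birch, came far later, so I reckoned nothing there. By the first reading of each run the ratio already stood, at 0.388. X did not show in it: at 10.0 min birch read 0.418, and ash, with twice the X, read 0.411.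

Next came the common fall. In ash, E dropped at 0.0903 min⁻¹ and G at 0.0874 min⁻¹, so E halved every 7.68 min, and 20 min spans 2.60 such half-lives.

Taking ρ as the large thing, I computed its correction. The last readings give 0.375, a drift of 0.0130, but birch's last E was 5.6%, read to 0.5 percentage points. I left the drift out and kept ρ for this flask at 20 min.

The forecast gave 0.39 there and 0.4 at 0.15 s, saying of the early value: “I take the equilibrium value as a weak guess with a very wide range”.

    D + L ⇌ G (K = 17.0 L mol⁻¹, k = 0.170 L mol⁻¹ s⁻¹)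
    2 X → Q (k = 500 L mol⁻¹ s⁻¹)
    D + L ⇌ E (K = 43.0 L mol⁻¹, k = 0.460 L mol⁻¹ s⁻¹)
    D + L → Z (k = 0.130 L mol⁻¹ s⁻¹)
    E + X ⇌ G + X, rate k5*[X]*[E] forward; the back reaction follows from the equilibrium constant (k = 5.00 L mol⁻¹ s⁻¹)
    2 X ⇌ J, settled at all times (K = 160 L mol⁻¹)

The flask gave 0.370 at 0.15 s and 0.400 at 20 min. The first stands beside the ratio of forward constants, k1/k3 = 0.370, and the second beside the ratio of equilibrium constants, K1/K3 = 0.395; kinetic and thermodynamic control lie 0.0258 apart here. A second flask, charged alike but with 4.4 mM of X, held 7.78% of E at 20 min; ρ times that is 3.07%, and it held 3.11% of G.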